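## Retrosynthetic overview

1. The two side arms on the adjacent ring CH carbons (CH=CH–O‑acyl and CH2COCH3) are the two ends of a cleaved 1‑methylcyclohexene, so the target comes from a cis‑fused bicyclic enone by ozonolysis, E‑enol acylation and desilylation.
2. The hydroxymethyl group comes from a Morita–Baylis–Hillman reaction; the quaternary carbon from a convex‑face 1,6‑addition of a side‑chain Grignard reagent (carbinol bought in (R)‑α‑hydroxy‑γ‑butyrolactone) to a bicyclic 2,4‑dienone.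
3. The seven‑membered ring forms in a Claisen ring expansion ([3,3]) of a 2‑methylidene‑5‑methyl‑5‑vinyl‑tetrahydrofuran, followed by Saegusa dehydrogenation.
4. That tetrahydrofuran comes from the Diels–Alder adduct of isoprene with (R)‑5‑(hydroxymethyl)butenolide (MeLi/vinylMgBr, glycol cleavage, lactol oxidation, Petasis methylenation); the butenolide stereocentre fixes both ring‑fusion centres and ends as the ring ketone carbon.
5. Ring order: cyclohexene (Diels–Alder), then cycloheptenone (Claisen), then the cyclohexene is opened last.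

Assumption: (R)‑5‑(hydroxymethyl)furan‑2(5H)‑one and (R)‑α‑hydroxy‑γ‑butyrolactone are bought as single enantiomers (the S forms would give the enantiomer of the target).

## Route

Step 1
Reactants: 1 (R)-3-hydroxyoxolan-2-one [(R)-α-hydroxy-γ-butyrolactone]
Product: 2 (R)-3-[(tert-butyldimethylsilyl)oxy]oxolan-2-one
Conditions: TBSCl, imidazole, DMF, rt
Reagents that add atoms: tert-butyldimethylsilyl chloride, CC(C)(C)[Si](C)(C)Cl
Why: O‑silylation (silyl ether formation) masks the purchased carbinol, whose configuration is not touched.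

Step 2
Reactants: 2 (R)-3-[(tert-butyldimethylsilyl)oxy]oxolan-2-one
Product: 3 (3R)-3-[(tert-butyldimethylsilyl)oxy]-2-methyloxolan-2-ol (methyl lactol, ring tautomer of the 5-hydroxypentan-2-one)
Conditions: MeLi (1.05 equiv), THF, −78 °C; aq. NH4Cl
Reagents that add atoms: methyllithium, [Li]C
Why: Organolithium mono‑addition to a lactone stops at the lithium hemiketal at −78 °C, so only one methyl is delivered and the stereocentre is untouched.

Step 3
Reactants: 3 (3R)-3-[(tert-butyldimethylsilyl)oxy]-2-methyloxolan-2-ol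
Product: 4 (R)-3-[(tert-butyldimethylsilyl)oxy]-4-methylpent-4-en-1-ol
Conditions: Ph3PCH3Br, KOtBu (3 equiv each), THF, 0 °C → rt
Reagents that add atoms: methyltriphenylphosphonium bromide, C[P+](c1ccccc1)(c1ccccc1)c1ccccc1.[Br-]
Why: Wittig methylenation of the open hydroxy‑ketone tautomer builds the isopropenyl group next to the stereocentre, which takes no part in the reaction.

Step 4
Reactants: 4 (R)-3-[(tert-butyldimethylsilyl)oxy]-4-methylpent-4-en-1-ol
Product: 5 (R)-5-bromo-3-[(tert-butyldimethylsilyl)oxy]-2-methylpent-1-ene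
Conditions: CBr4, PPh3, CH2Cl2, 0 °C
Reagents that add atoms: carbon tetrabromide, BrC(Br)(Br)Br
Why: Appel bromination converts the primary alcohol into the bromide needed for the Grignard reagent without affecting the silyloxy stereocentre.

Step 5
Reactants: 6 (R)-5-(hydroxymethyl)furan-2(5H)-one; 7 isoprene (2-methylbuta-1,3-diene)
Product: 8 (3R,3aR,7aS)-3-(hydroxymethyl)-5-methyl-3a,4,7,7a-tetrahydro-2-benzofuran-1(3H)-one
Conditions: EtAlCl2 (2.2 equiv), isoprene (5 equiv), CH2Cl2, −40 °C → rt; aq. HCl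
Reagents that add atoms: none
Why: In this Lewis‑acid‑promoted Diels–Alder cycloaddition (the first equivalent of EtAlCl2 turns the hydroxyl into its aluminium alkoxide) isoprene adds suprafacially to the face anti to the C5 CH2O group, which sets both cis ring‑fusion centres from the purchased one, and its more nucleophilic C1 bonds to the lactone β‑carbon to give the 5‑methyl ("para") regioisomer.

Step 6
Reactants: 8 (3R,3aR,7aS)-3-(hydroxymethyl)-5-methyl-3a,4,7,7a-tetrahydro-2-benzofuran-1(3H)-one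
Product: 10 (1R)-1-[(1R,6S)-6-(2-hydroxybut-3-en-2-yl)-3-methylcyclohex-3-en-1-yl]ethane-1,2-diol (both tertiary carbinol epimers), via methyl lactol 9 (not isolated)
Conditions: MeLi (2.05 equiv), THF, −78 °C; then CH2=CHMgBr (3 equiv), −78 → 0 °C; aq. NH4Cl
Reagents that add atoms: methyllithium, [Li]C; vinylmagnesium bromide, C=C[Mg]Br
Why: Sequential organolithium then Grignard addition to the lactone carbonyl (the lithium hemiketal survives at −78 °C and opens to the methyl ketone on warming) gives the methyl vinyl carbinol, whose new centre needs no control because it becomes sp2 in step 8.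

Step 7
Reactants: 10 (1R)-1-[(1R,6S)-6-(2-hydroxybut-3-en-2-yl)-3-methylcyclohex-3-en-1-yl]ethane-1,2-diol
Product: 12 (3aS,7aR)-3-ethenyl-3,6-dimethyl-3a,4,7,7a-tetrahydro-2-benzofuran-1(3H)-one (both C3 epimers), via lactol 11 (not isolated)
Conditions: NaIO4, THF/H2O, 0 °C; extract; then TEMPO (10 mol %), PhI(OAc)2, CH2Cl2, rt
Reagents that add atoms: none
Why: Periodate glycol cleavage gives an aldehyde that is trapped at once by the cis tertiary hydroxyl as a lactol, protecting the adjacent ring‑fusion centre from epimerisation, and TEMPO oxidation then gives the γ‑lactone.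

Step 8
Reactants: 12 (3aS,7aR)-3-ethenyl-3,6-dimethyl-3a,4,7,7a-tetrahydro-2-benzofuran-1(3H)-one
Product: 14 (4aR,9aS)-3,9-dimethyl-1,4,4a,6,7,9a-hexahydro-5H-benzo[7]annulen-5-one, via exocyclic enol ether 13 (not isolated)
Conditions: Cp2TiMe2, toluene, 70 °C, dark; filter (basic Al2O3); then toluene, 170 °C, sealed tube
Reagents that add atoms: dimethyltitanocene, C[Ti](C)(C1C=CC=C1)C1C=CC=C1
Why: Petasis methylenation gives the 2‑methylidene‑5‑vinyl‑tetrahydrofuran, whose Claisen rearrangement ([3,3]) forms the C6–C7 bond and thereby the seven‑membered ring, while both carbinol epimers converge because that carbon becomes sp2 and the ring‑fusion centres are untouched.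

Step 9
Reactants: 14 (4aR,9aS)-3,9-dimethyl-1,4,4a,6,7,9a-hexahydro-5H-benzo[7]annulen-5-one
Product: 16 (4aR,9aS)-3,9-dimethyl-1,4,4a,9a-tetrahydro-5H-benzo[7]annulen-5-one, via trimethylsilyl enol ether 15 (not isolated)
Conditions: LiN(CHMe2)2, TMSCl, THF, −78 °C; then Pd(OAc)2 (10 mol %), O2 (1 atm), DMSO, rt
Reagents that add atoms: none
Why: Kinetic enolisation at the CH2 side (not at the ring‑fusion CH) followed by Saegusa–Ito oxidation gives the linearly conjugated 2,4‑dienone without disturbing the ring fusion.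

Step 10
Reactants: 16 (4aR,9aS)-3,9-dimethyl-1,4,4a,9a-tetrahydro-5H-benzo[7]annulen-5-one; 5 (R)-5-bromo-3-[(tert-butyldimethylsilyl)oxy]-2-methylpent-1-ene
Product: 20 (4aR,9S,9aS)-9-{(3R)-3-[(tert-butyldimethylsilyl)oxy]-4-methylpent-4-en-1-yl}-3,9-dimethyl-1,4,4a,8,9,9a-hexahydro-5H-benzo[7]annulen-5-one, via Grignard reagent 17 (not isolated), via silyl dienol ether 18 (not isolated), via deconjugated enone 19 (not isolated)
Conditions: 5, Mg, THF → 17; CuBr·SMe2 (20 mol %), TMSCl, THF, −78 → −30 °C, add 16; 1 M HCl, 0 °C; then DBU (0.2 equiv), CH2Cl2, 0 °C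
Reagents that add atoms: none
Why: Copper‑catalysed 1,6‑conjugate addition places the side chain on C9 from the convex face of the cis‑fused bicycle (anti to the cyclohexene ring), which sets the quaternary centre with methyl cis to the ring CH2, and mild base then moves the double bond into conjugation via the doubly activated C6–H without touching C4a.

Step 11
Reactants: 20 (4aR,9S,9aS)-9-{(3R)-3-[(tert-butyldimethylsilyl)oxy]-4-methylpent-4-en-1-yl}-3,9-dimethyl-1,4,4a,8,9,9a-hexahydro-5H-benzo[7]annulen-5-one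
Product: 21 (4aR,9S,9aS)-9-{(3R)-3-[(tert-butyldimethylsilyl)oxy]-4-methylpent-4-en-1-yl}-6-(hydroxymethyl)-3,9-dimethyl-1,4,4a,8,9,9a-hexahydro-5H-benzo[7]annulen-5-one
Conditions: aq. HCHO (37 %), DMAP (0.5 equiv), THF/H2O, rt
Reagents that add atoms: formaldehyde, C=O
Why: Morita–Baylis–Hillman hydroxymethylation puts CH2OH on the enone α‑carbon (the β‑carbon is an unsubstituted CH) and creates no stereocentre.

Step 12
Reactants: 21 (the 6-(hydroxymethyl) enone)
Product: 22 (4aR,9S,9aS)-6-{[(tert-butyldimethylsilyl)oxy]methyl}-9-{(3R)-3-[(tert-butyldimethylsilyl)oxy]-4-methylpent-4-en-1-yl}-3,9-dimethyl-1,4,4a,8,9,9a-hexahydro-5H-benzo[7]annulen-5-one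
Conditions: TBSCl, imidazole, DMF, 0 °C → rt
Reagents that add atoms: tert-butyldimethylsilyl chloride, CC(C)(C)[Si](C)(C)Cl
Why: O‑silylation protects the primary allylic alcohol so that only the aldehyde enol is acylated in step 14.

Step 13
Reactants: 22 (the bis-silyl bicyclic enone)
Product: 24 {(1S,2R,7S)-4-{[(tert-butyldimethylsilyl)oxy]methyl}-7-{(3R)-3-[(tert-butyldimethylsilyl)oxy]-4-methylpent-4-en-1-yl}-7-methyl-3-oxo-2-(2-oxopropyl)cyclohept-4-en-1-yl}acetaldehyde, via secondary ozonide 23 (not isolated)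
Conditions: O3 (1.0 equiv, Sudan Red 7B end point), pyridine (2 equiv), CH2Cl2, −78 °C; then Me2S, −78 °C → rt
Reagents that add atoms: ozone, [O-][O+]=O
Why: Chemoselective ozonolysis cleaves the electron‑rich trisubstituted ring alkene ahead of the enone and of the isopropenyl group (deactivated by its allylic silyloxy group), releasing the cis acetonyl and formylmethyl arms with all stereocentres intact.

Step 14
Reactants: 24 (the keto aldehyde)
Product: 25 (E)-2-{(1S,2R,7S)-4-{[(tert-butyldimethylsilyl)oxy]methyl}-7-{(3R)-3-[(tert-butyldimethylsilyl)oxy]-4-methylpent-4-en-1-yl}-7-methyl-3-oxo-2-(2-oxopropyl)cyclohept-4-en-1-yl}ethenyl 3-methylbut-2-enoate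
Conditions: (Me2C=CHCO)2O, Et3N, DMAP (cat.), CH2Cl2, 0 °C → rt
Reagents that add atoms: 3-methylbut-2-enoic anhydride, CC(C)=CC(=O)OC(=O)C=C(C)C
Why: O‑acylation of the aldehyde enol (enol ester formation) is much faster than for the two ketones and gives the trans enol ester, favoured because the bulky ring carbon sits anti to the acyloxy group.

Step 15
Reactants: 25 (the bis-silyl enol ester)
Product: 26 (E)-2-{(1S,2R,7S)-7-[(3R)-3-hydroxy-4-methylpent-4-en-1-yl]-4-(hydroxymethyl)-7-methyl-3-oxo-2-(2-oxopropyl)cyclohept-4-en-1-yl}ethenyl 3-methylbut-2-enoate (CNP0257974.2)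
Conditions: HF·pyridine, pyridine/THF, 0 °C → rt
Reagents that add atoms: none
Why: Buffered fluoride desilylation frees both hydroxyls without touching the enol ester, the enone or the epimerisable CH next to the ring ketone.

## Compound list

1 | (R)-3-hydroxyoxolan-2-one | O[C@@H]1CCOC1=O | starting material
2 | (R)-3-[(tert-butyldimethylsilyl)oxy]oxolan-2-one | CC(C)(C)[Si](C)(C)O[C@@H]1CCOC1=O | intermediate
3 | (3R)-3-[(tert-butyldimethylsilyl)oxy]-2-methyloxolan-2-ol | CC1(O)OCC[C@H]1O[Si](C)(C)C(C)(C)C | intermediate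
4 | (R)-3-[(tert-butyldimethylsilyl)oxy]-4-methylpent-4-en-1-ol | C=C(C)[C@@H](CCO)O[Si](C)(C)C(C)(C)C | intermediate
5 | (R)-5-bromo-3-[(tert-butyldimethylsilyl)oxy]-2-methylpent-1-ene | C=C(C)[C@@H](CCBr)O[Si](C)(C)C(C)(C)C | intermediate
6 | (R)-5-(hydroxymethyl)furan-2(5H)-one | O=C1C=C[C@H](CO)O1 | starting material
7 | isoprene | C=CC(C)=C | starting material
8 | (3R,3aR,7aS)-3-(hydroxymethyl)-5-methyl-3a,4,7,7a-tetrahydro-2-benzofuran-1(3H)-one | O=C1[C@H]2CC=C(C)C[C@H]2[C@H](CO)O1 | intermediate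
9 | (3R,3aR,7aS)-3-(hydroxymethyl)-1,5-dimethyl-1,3,3a,4,7,7a-hexahydro-2-benzofuran-1-ol (methyl lactol) | CC1(O)[C@H]2CC=C(C)C[C@H]2[C@H](CO)O1 | intermediate
10 | (1R)-1-[(1R,6S)-6-(2-hydroxybut-3-en-2-yl)-3-methylcyclohex-3-en-1-yl]ethane-1,2-diol | C=CC(C)(O)[C@H]1CC=C(C)C[C@H]1[C@@H](O)CO | intermediate
11 | (3aS,7aR)-3-ethenyl-3,6-dimethyl-1,3,3a,4,7,7a-hexahydro-2-benzofuran-1-ol (lactol) | OC1OC(C)(C=C)[C@H]2CC=C(C)C[C@@H]12 | intermediate
12 | (3aS,7aR)-3-ethenyl-3,6-dimethyl-3a,4,7,7a-tetrahydro-2-benzofuran-1(3H)-one | O=C1OC(C)(C=C)[C@H]2CC=C(C)C[C@@H]12 | intermediate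
13 | (3aS,7aR)-3-ethenyl-3,6-dimethyl-1-methylidene-1,3,3a,4,7,7a-hexahydro-2-benzofuran | C=C1OC(C)(C=C)[C@H]2CC=C(C)C[C@@H]12 | intermediate
14 | (4aR,9aS)-3,9-dimethyl-1,4,4a,6,7,9a-hexahydro-5H-benzo[7]annulen-5-one | O=C1CCC=C(C)[C@H]2CC=C(C)C[C@@H]12 | intermediate
15 | {[(4aR,9aS)-3,9-dimethyl-4,4a,7,9a-tetrahydro-1H-benzo[7]annulen-5-yl]oxy}trimethylsilane | C[Si](C)(C)OC1=CCC=C(C)[C@H]2CC=C(C)C[C@@H]12 | intermediate
16 | (4aR,9aS)-3,9-dimethyl-1,4,4a,9a-tetrahydro-5H-benzo[7]annulen-5-one | O=C1C=CC=C(C)[C@H]2CC=C(C)C[C@@H]12 | intermediate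
17 | {(3R)-3-[(tert-butyldimethylsilyl)oxy]-4-methylpent-4-en-1-yl}magnesium bromide | C=C(C)[C@@H](CC[Mg]Br)O[Si](C)(C)C(C)(C)C | intermediate
18 | trimethylsilyl 5,7-dienol ether of 20 | C[Si](C)(C)OC1=CC=C[C@](C)(CC[C@@H](O[Si](C)(C)C(C)(C)C)C(C)=C)[C@H]2CC=C(C)C[C@@H]12 | intermediate
19 | 7,8-ene (deconjugated) isomer of 20 | O=C1CC=C[C@](C)(CC[C@@H](O[Si](C)(C)C(C)(C)C)C(C)=C)[C@H]2CC=C(C)C[C@@H]12 | intermediate
20 | (4aR,9S,9aS)-9-{(3R)-3-[(tert-butyldimethylsilyl)oxy]-4-methylpent-4-en-1-yl}-3,9-dimethyl-1,4,4a,8,9,9a-hexahydro-5H-benzo[7]annulen-5-one | O=C1C=CC[C@](C)(CC[C@@H](O[Si](C)(C)C(C)(C)C)C(C)=C)[C@H]2CC=C(C)C[C@@H]12 | intermediate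
21 | 6-(hydroxymethyl) derivative of 20 | O=C1C(CO)=CC[C@](C)(CC[C@@H](O[Si](C)(C)C(C)(C)C)C(C)=C)[C@H]2CC=C(C)C[C@@H]12 | intermediate
22 | 6-{[(tert-butyldimethylsilyl)oxy]methyl} derivative of 20 | O=C1C(CO[Si](C)(C)C(C)(C)C)=CC[C@](C)(CC[C@@H](O[Si](C)(C)C(C)(C)C)C(C)=C)[C@H]2CC=C(C)C[C@@H]12 | intermediate
23 | secondary ozonide (1,2,4-trioxolane across C2–C3) of 22 | O=C1C(CO[Si](C)(C)C(C)(C)C)=CC[C@](C)(CC[C@@H](O[Si](C)(C)C(C)(C)C)C(C)=C)[C@H]2CC3OOC(C)(O3)C[C@@H]12 | intermediate
24 | {(1S,2R,7S)-4-{[(tert-butyldimethylsilyl)oxy]methyl}-7-{(3R)-3-[(tert-butyldimethylsilyl)oxy]-4-methylpent-4-en-1-yl}-7-methyl-3-oxo-2-(2-oxopropyl)cyclohept-4-en-1-yl}acetaldehyde | O=C1C(CO[Si](C)(C)C(C)(C)C)=CC[C@](C)(CC[C@@H](O[Si](C)(C)C(C)(C)C)C(C)=C)[C@@H](CC=O)[C@H]1CC(C)=O | intermediate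
25 | bis(tert-butyldimethylsilyl) ether of the target | O=C1C(CO[Si](C)(C)C(C)(C)C)=CC[C@](C)(CC[C@@H](O[Si](C)(C)C(C)(C)C)C(C)=C)[C@@H](/C=C/OC(=O)C=C(C)C)[C@H]1CC(C)=O | intermediate
26 | (E)-2-{(1S,2R,7S)-7-[(3R)-3-hydroxy-4-methylpent-4-en-1-yl]-4-(hydroxymethyl)-7-methyl-3-oxo-2-(2-oxopropyl)cyclohept-4-en-1-yl}ethenyl 3-methylbut-2-enoate | O=C1C(CO)=CC[C@](C)(CC[C@@H](O)C(C)=C)[C@@H](/C=C/OC(=O)C=C(C)C)[C@H]1CC(C)=O | target

## Step count and risks

Total step count: 15 (side chain 4 steps, core 11 steps). Longest linear sequence: 11 steps (steps 5 to 15, from 6).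

The three steps most likely to fail:

Step 10 (1,6‑addition forming the quaternary carbon). The δ‑carbon is fully substituted, so 1,4‑attack at C7 or simple enolisation of 16 may win. The fallback sets out from dienone 16 and bromide 5 and uses no preformed organometallic: a nickel‑catalysed reductive conjugate addition (NiCl2(MeOCH2CH2OMe) 10 mol %, neocuproine, Mn, Et3SiCl, DMF) in which a siloxy‑pentadienyl nickel species captures the alkyl radical at the hindered terminus from the convex face and gives the triethylsilyl dienol ether F1. Brief aqueous acid and the same DBU equilibration bring it back to the route at enone 20.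

Step 11 (Morita–Baylis–Hillman). Seven‑membered enones next to a quaternary centre react slowly, and long exposure to aqueous amine could epimerise C4a. The fallback sets out from enone 20: iodine and pyridine in CH2Cl2 give the 2‑iodo enone F2 by addition–elimination, and a Stille coupling with Bu3SnCH2OH (Pd(PPh3)4, dioxane, 80 °C) installs the hydroxymethyl group under neutral conditions, coming back at 21.

Step 14 (enol ester formation). The 1,6‑keto aldehyde can undergo intramolecular aldol reaction, the centre next to the ring ketone can epimerise under amine base, and E/Z control is not assured. The fallback sets out from keto aldehyde 24: selective soft enolisation of the aldehyde (TMSOTf 1.05 equiv, Et3N, CH2Cl2, −78 °C) gives the trimethylsilyl enol ether F3. Acyl transfer with 3‑methylbut‑2‑enoyl fluoride and CsF in MeCN, with no free amine base, followed by iodine‑catalysed equilibration to the trans isomer, comes back at 25.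

## Further compounds

F1 | step 10 | triethylsilyl 5,7-dienol ether of 20 | CC[Si](CC)(CC)OC1=CC=C[C@](C)(CC[C@@H](O[Si](C)(C)C(C)(C)C)C(C)=C)[C@H]2CC=C(C)C[C@@H]12
F2 | step 11 | 6-iodo derivative of 20 | O=C1C(I)=CC[C@](C)(CC[C@@H](O[Si](C)(C)C(C)(C)C)C(C)=C)[C@H]2CC=C(C)C[C@@H]12
F3 | step 14 | trimethylsilyl enol ether of aldehyde 24 | O=C1C(CO[Si](C)(C)C(C)(C)C)=CC[C@](C)(CC[C@@H](O[Si](C)(C)C(C)(C)C)C(C)=C)[C@@H](C=CO[Si](C)(C)C)[C@H]1CC(C)=O
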